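**Retrosynthetic overview**

1. Euchrenone a16 is a (2S)-5,7-dihydroxy-8-prenylflavanone whose ring B carries a fused 2,2-dimethyldihydropyran ring; the last step only frees the two phenols from silyl ethers.
2. Key disconnection: ring C is opened at O1–C2 and at C4–C4a. This leads back to a 2-prenylphloroglucinol bis-silyl ether with one free OH (ring A) and an E-cinnamoyl chloride that carries ring B and C2–C3–C4. Forward, ortho C-acylation to a 2'-hydroxychalcone and catalytic asymmetric oxa-Michael closure run in one operation, following the chalcone-to-flavanone logic of the biosynthesis.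
3. Enabling feature: in ring A, O1 on C8a lies between C8 (blocked by the prenyl group) and C4a (free, activated by the oxygens on C5, C7 and C8a). In ring C, C4 and C2 are 1,3-related, so an acyl group guided by O1 to C4a brings an enone whose β-carbon C2 is within reach of O1; the silylated oxygen on C5 cannot compete.
4. Ring A fragment: phloroglucinol, bis-silylation, Pd-catalysed O-(1,1-dimethylallyl)ation, aromatic Claisen rearrangement (prenyl ortho to the free OH). Ring B fragment: 4-bromophenol and isoprene to the chroman, Heck reaction with acrylic acid, acid chloride.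
5. Order of ring formation: rings A and B are bought as benzene rings, the dihydropyran ring on ring B closes first (step 5), ring C closes last (step 8).

Key step: step 8

Assumption: of the two pseudoenantiomeric cinchona thioureas, the quinidine-derived one is taken to give the (2S) product; should the sense of induction be the opposite, the quinine-derived catalyst replaces it without other change.

**Route**

Step 1
Reactants: 1 phloroglucinol (benzene-1,3,5-triol)
Product: 2 3,5-bis(tert-butyldimethylsilyloxy)phenol
Conditions: TBSCl (2.0 equiv), imidazole, DMF, 0 °C to rt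
Reagents that add atoms: tert-butyldimethylsilyl chloride (TBSCl), CC(C)(C)[Si](C)(C)Cl
Why: Imidazole-mediated O-silylation of a symmetric triphenol should give the bis-silyl ether as the main component of a statistical mixture at two equivalents of TBSCl, the mono- and tris-ethers being separable and recyclable.

Step 2
Reactants: 3 2-methylbut-3-en-2-ol
Product: 4 methyl 2-methylbut-3-en-2-yl carbonate
Conditions: ClCO2Me, pyridine, DMAP (cat.), CH2Cl2, 0 °C to rt
Reagents that add atoms: methyl chloroformate, COC(=O)Cl
Why: O-Acylation of a tertiary allylic alcohol by a chloroformate under nucleophilic catalysis (carbonate formation) is the standard entry to this class of allylic carbonates.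

Step 3
Reactants: 2 3,5-bis(tert-butyldimethylsilyloxy)phenol, 4 methyl 2-methylbut-3-en-2-yl carbonate
Product: 5 1,3-bis(tert-butyldimethylsilyloxy)-5-(2-methylbut-3-en-2-yloxy)benzene
Conditions: Pd(PPh3)4 (3 mol%), THF, 0 °C
Reagents that add atoms: none
Why: Tsuji–Trost O-allylation, in which zerovalent palladium ionises the tertiary carbonate with loss of CO2, the methoxide set free deprotonates the phenol, and the phenoxide attacks the more substituted terminus of the 1,1-dimethyl-π-allyl complex under kinetic control at low temperature, as known for the reverse prenylation of phenols.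

Step 4
Reactants: 5 1,3-bis(tert-butyldimethylsilyloxy)-5-(2-methylbut-3-en-2-yloxy)benzene
Product: 6 3,5-bis(tert-butyldimethylsilyloxy)-2-(3-methylbut-2-enyl)phenol
Conditions: PhNEt2, 120 °C
Reagents that add atoms: none
Why: Aromatic Claisen rearrangement, a [3,3]-sigmatropic shift that turns the 1,1-dimethylallyl ether into a normal prenyl group on the ortho carbon (the two ortho positions are equivalent) and after tautomerisation frees the phenol beside it, which fixes the prenyl group at the future C8 next to the future O1.

Step 5
Reactants: 7 4-bromophenol, 8 isoprene (2-methylbuta-1,3-diene)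
Product: 9 6-bromo-2,2-dimethylchroman
Conditions: AgOSO2CF3 (5 mol%), ClCH2CH2Cl, rt to 50 °C
Reagents that add atoms: none
Why: Lewis-acid-catalysed Friedel–Crafts ortho-prenylation of the phenol by isoprene followed by Markovnikov hydroalkoxylation of the trisubstituted alkene should close the 2,2-dimethyldihydropyran ring, the para position being blocked by bromine.

Step 6
Reactants: 9 6-bromo-2,2-dimethylchroman, 10 acrylic acid
Product: 11 (E)-3-(2,2-dimethylchroman-6-yl)acrylic acid
Conditions: Pd(OAc)2 (2 mol%), P(o-tol)3 (4 mol%), Et3N, DMF, 100 °C; aq. HCl on work-up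
Reagents that add atoms: none
Why: Mizoroki–Heck reaction of an aryl bromide with acrylic acid, in which syn-insertion and syn-β-hydride elimination should give the E-cinnamic acid.

Step 7
Reactants: 11 (E)-3-(2,2-dimethylchroman-6-yl)acrylic acid
Product: 12 (E)-3-(2,2-dimethylchroman-6-yl)acryloyl chloride
Conditions: (COCl)2, DMF (cat.), CH2Cl2, 0 °C to rt
Reagents that add atoms: oxalyl chloride, O=C(Cl)C(=O)Cl
Why: Acid chloride formation through the Vilsmeier-type chloroiminium salt from DMF and oxalyl chloride is mild enough for the chroman ether and the E-alkene.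

Step 8
Reactants: 6 3,5-bis(tert-butyldimethylsilyloxy)-2-(3-methylbut-2-enyl)phenol, 12 (E)-3-(2,2-dimethylchroman-6-yl)acryloyl chloride
Product: 14 (2S)-5,7-bis(tert-butyldimethylsilyloxy)-2-(2,2-dimethylchroman-6-yl)-8-(3-methylbut-2-enyl)chroman-4-one, via 2'-hydroxychalcone 13 (not isolated)
Conditions: 6 (2.0 equiv, surplus recovered), EtMgBr (2.0 equiv), Et2O then toluene, 0 °C to rt; 12 (1.0 equiv), toluene, rt; cold aq. NH4Cl wash, dried toluene phase carried on; 1-[3,5-bis(trifluoromethyl)phenyl]-3-(9-deoxy-9-epi-quinidin-9-yl)thiourea (10 mol%), toluene, −20 °C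
Reagents that add atoms: none
Why: The bromomagnesium phenolate of 6 binds the acid chloride at magnesium and delivers the acyl group through a cyclic transition state to C4a, the only free carbon ortho to O1 because C8 carries the prenyl group; this forms the C4–C4a bond as in the known ortho-specific, Friedel–Crafts-type template acylation of magnesium phenolates with α,β-unsaturated acid chlorides, the second equivalent of phenolate taking up the HCl. The chelate between O1, magnesium and the C4 carbonyl oxygen keeps the phenolate oxygen turned away from C2, so ring C should not close before the chiral catalyst is present. After removal of magnesium the bifunctional thiourea closes ring C by a 6-endo-trig intramolecular oxa-Michael addition of O1 to C2, the closest precedent being cinchona-catalysed cyclisations of 2'-hydroxychalcones and of ortho-enoyl phenols of the phloroglucinol series. The C2 stereocentre is under catalyst control: the thiourea hydrogen-bonds the C4 carbonyl while the quinuclidinium–phenoxide ion pair delivers O1 to one enantioface of the E-enone. The step needs C- over O-acylation and ortho over para attack (secured by the magnesium template in toluene and the blocked C8), closure through O1 and not through the oxygen on C5 (secured by its silyl ether), and a slow racemic background closure (secured by low temperature and the non-polar solvent).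

Step 9
Reactants: 14 (2S)-5,7-bis(tert-butyldimethylsilyloxy)-2-(2,2-dimethylchroman-6-yl)-8-(3-methylbut-2-enyl)chroman-4-one
Product: 15 Euchrenone a16, (2S)-2-(2,2-dimethylchroman-6-yl)-5,7-dihydroxy-8-(3-methylbut-2-enyl)chroman-4-one
Conditions: Bu4NF, AcOH (1:1), THF, 0 °C
Reagents that add atoms: none
Why: Fluoride-induced cleavage of the two aryl silyl ethers (desilylation driven by Si–F bond formation) with acetic acid as buffer keeps the liberated phenols protonated, so ring C should not open by retro-oxa-Michael elimination and the C2 configuration is kept, while the prenyl group and the chroman ring are inert.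

**Compound list**

1 | phloroglucinol (benzene-1,3,5-triol) | Oc1cc(O)cc(O)c1 | starting material
2 | 3,5-bis(tert-butyldimethylsilyloxy)phenol | CC(C)(C)[Si](C)(C)Oc1cc(O)cc(O[Si](C)(C)C(C)(C)C)c1 | intermediate
3 | 2-methylbut-3-en-2-ol | C=CC(C)(C)O | starting material
4 | methyl 2-methylbut-3-en-2-yl carbonate | C=CC(C)(C)OC(=O)OC | intermediate
5 | 1,3-bis(tert-butyldimethylsilyloxy)-5-(2-methylbut-3-en-2-yloxy)benzene | C=CC(C)(C)Oc1cc(O[Si](C)(C)C(C)(C)C)cc(O[Si](C)(C)C(C)(C)C)c1 | intermediate
6 | 3,5-bis(tert-butyldimethylsilyloxy)-2-(3-methylbut-2-enyl)phenol | CC(C)=CCc1c(O)cc(O[Si](C)(C)C(C)(C)C)cc1O[Si](C)(C)C(C)(C)C | intermediate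
7 | 4-bromophenol | Oc1ccc(Br)cc1 | starting material
8 | isoprene (2-methylbuta-1,3-diene) | C=CC(C)=C | starting material
9 | 6-bromo-2,2-dimethylchroman | CC1(C)CCc2cc(Br)ccc2O1 | intermediate
10 | acrylic acid | C=CC(=O)O | starting material
11 | (E)-3-(2,2-dimethylchroman-6-yl)acrylic acid | CC1(C)CCc2cc(/C=C/C(=O)O)ccc2O1 | intermediate
12 | (E)-3-(2,2-dimethylchroman-6-yl)acryloyl chloride | CC1(C)CCc2cc(/C=C/C(=O)Cl)ccc2O1 | intermediate
13 | (E)-1-[2-hydroxy-4,6-bis(tert-butyldimethylsilyloxy)-3-(3-methylbut-2-enyl)phenyl]-3-(2,2-dimethylchroman-6-yl)prop-2-en-1-one (2'-hydroxychalcone, not isolated) | CC(C)=CCc1c(O)c(C(=O)/C=C/c2ccc3OC(C)(C)CCc3c2)c(O[Si](C)(C)C(C)(C)C)cc1O[Si](C)(C)C(C)(C)C | intermediate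
14 | (2S)-5,7-bis(tert-butyldimethylsilyloxy)-2-(2,2-dimethylchroman-6-yl)-8-(3-methylbut-2-enyl)chroman-4-one | CC(C)=CCc1c(O[Si](C)(C)C(C)(C)C)cc(O[Si](C)(C)C(C)(C)C)c2c1O[C@H](c1ccc3c(c1)CCC(C)(C)O3)CC2=O | intermediate
15 | Euchrenone a16, (2S)-2-(2,2-dimethylchroman-6-yl)-5,7-dihydroxy-8-(3-methylbut-2-enyl)chroman-4-one | CC(C)=CCc1c(O)cc(O)c2c1O[C@H](c1ccc3c(c1)CCC(C)(C)O3)CC2=O | target

**Step count and risks**

Total step count: 9. Longest linear sequence: 5 steps (steps 1, 3, 4, 8, 9 from phloroglucinol; equally steps 5, 6, 7, 8, 9 from 4-bromophenol).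

Steps most likely to fail:

1. Step 8. What may go wrong: O-acylation of the phenolate instead of C-acylation and, above all, insufficient facial discrimination in the ring closure (uncatalysed or magnesium-promoted background cyclisation, or ring opening and re-closure of the product), which would erode the enantiomeric purity. The fallback sets out from 6 and 9 and comes back at 14; it sets the C2 stereocentre by asymmetric C–C bond formation instead. Phenol 6 is C-acetylated through its bromomagnesium phenolate with acetyl chloride in toluene to 1-[2-hydroxy-4,6-bis(tert-butyldimethylsilyloxy)-3-(3-methylbut-2-enyl)phenyl]ethanone F1. N,N-Dimethylformamide dimethyl acetal converts this into (E)-3-(dimethylamino)-1-[2-hydroxy-4,6-bis(tert-butyldimethylsilyloxy)-3-(3-methylbut-2-enyl)phenyl]prop-2-en-1-one F2, which closes with loss of dimethylamine (p-TsOH cat., toluene, 60 °C) to 5,7-bis(tert-butyldimethylsilyloxy)-8-(3-methylbut-2-enyl)chromen-4-one F3. Bromide 9 is borylated with B2(OH)4 (Pd(OAc)2, XPhos, KOAc, EtOH, 80 °C) to (2,2-dimethylchroman-6-yl)boronic acid F4. Conjugate addition of F4 to F3 with Pd(OCOCF3)2 and the enantiomer of 4-tert-butyl-2-(pyridin-2-yl)-4,5-dihydrooxazole that delivers the aryl group to the face giving 2S (NH4PF6, H2O, ClCH2CH2Cl, 60 °C), a known reaction type for flavanones from chromones, should give 14.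

2. Step 3. What may go wrong: attack of the phenoxide on the unsubstituted terminus of the π-allyl complex (linear prenyl ether) or C-allylation of the electron-rich ring. The fallback sets out from 2 and comes back at 5. Copper-catalysed propargylic etherification of 2 with 3-chloro-3-methylbut-1-yne (CuCl2·2H2O cat., DBU, MeCN, 0 °C) can only give the tertiary ether 1,3-bis(tert-butyldimethylsilyloxy)-5-(2-methylbut-3-yn-2-yloxy)benzene F5. Lindlar semi-hydrogenation (H2, Pd/CaCO3 poisoned with Pb(OAc)2, quinoline, EtOAc) then gives 5.

3. Step 5. What may go wrong: slow ring alkylation of the weakly nucleophilic bromophenol, which would lose out to oligomerisation of isoprene and to over-alkylation. The fallback sets out from 7 and comes back at 9. Phenol 7 and 3-methylbut-2-enoic acid in P2O5/MeSO3H at 70 °C should give, by Friedel–Crafts acylation and oxa-Michael closure, 6-bromo-2,2-dimethylchroman-4-one F6. Ionic hydrogenation of the aryl ketone (Et3SiH, CF3CO2H, rt) removes the carbonyl oxygen and gives 9.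

**Further compounds**

F1 | step 8 | 1-[2-hydroxy-4,6-bis(tert-butyldimethylsilyloxy)-3-(3-methylbut-2-enyl)phenyl]ethanone | CC(=O)c1c(O)c(CC=C(C)C)c(O[Si](C)(C)C(C)(C)C)cc1O[Si](C)(C)C(C)(C)C
F2 | step 8 | (E)-3-(dimethylamino)-1-[2-hydroxy-4,6-bis(tert-butyldimethylsilyloxy)-3-(3-methylbut-2-enyl)phenyl]prop-2-en-1-one | CN(C)/C=C/C(=O)c1c(O)c(CC=C(C)C)c(O[Si](C)(C)C(C)(C)C)cc1O[Si](C)(C)C(C)(C)C
F3 | step 8 | 5,7-bis(tert-butyldimethylsilyloxy)-8-(3-methylbut-2-enyl)chromen-4-one | CC(C)=CCc1c(O[Si](C)(C)C(C)(C)C)cc(O[Si](C)(C)C(C)(C)C)c2c(=O)ccoc12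
F4 | step 8 | (2,2-dimethylchroman-6-yl)boronic acid | CC1(C)CCc2cc(B(O)O)ccc2O1
F5 | step 3 | 1,3-bis(tert-butyldimethylsilyloxy)-5-(2-methylbut-3-yn-2-yloxy)benzene | C#CC(C)(C)Oc1cc(O[Si](C)(C)C(C)(C)C)cc(O[Si](C)(C)C(C)(C)C)c1
F6 | step 5 | 6-bromo-2,2-dimethylchroman-4-one | CC1(C)CC(=O)c2cc(Br)ccc2O1
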